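**Retrosynthetic overview**
- Feature: spiro C5 is stereogenic only because its ring A neighbours differ (C1 carries the side chain, C4 a methyl). With C8 as a carbonyl the two arms of ring B (C6=C7 and C10=C9) are identical, so ring B is carried as a cyclohexa-2,5-dienone.
- Key disconnection C5–C1: para C-alkylation of a phenoxide by a C1 mesylate closes ring A onto the arene that becomes ring B. C4 (Rh-catalysed arylation) and C1'/C1 (anti-crotylboration, then inversion at C1) are set in the open chain.
- C5 is fixed afterwards by the C2' hydroxyl, which adds to C6 as a temporary cis-fused ether. The other arm is hydrogenated and the ether reopened to the C6=C7 enone, which becomes C7=C8(Me).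
- C2'–C3' by copper-catalysed alkyl–alkyl coupling with a C3'–C6' Grignard reagent; C9–OH last, by SeO2 oxidation and CBS reduction.
- Ring order: ring B (aromatic, from 1), ring A (step 9), temporary tetrahydropyran (closed in step 10, opened in step 12).

Key step: step 9

Remark: atoms are labelled as in the target (ring A C1–C4, spiro C5, ring B C6–C10, side chain C1'–C6'). The senses of induction quoted for (R)-BINAP, (+)-Ipc2BOMe and the (R)-oxazaborolidine follow the accepted transition-state models and are assumptions to be confirmed on the first intermediates.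

**Route**

Step 1
Reactants: 1 4-(benzyloxy)phenylboronic acid; 2 ethyl (E)-but-2-enoate
Product: 3 ethyl (S)-3-[4-(benzyloxy)phenyl]butanoate
Conditions: [Rh(acac)(C2H4)2] (3 mol %), (R)-BINAP (3.3 mol %), 1 (2.5 equiv), 1,4-dioxane/H2O 10:1, 100 °C
Reagents that add atoms: none
Why: Hayashi–Miyaura rhodium-catalysed asymmetric 1,4-addition, in which the aryl–rhodium/(R)-BINAP species should insert the (E)-enoate on the face that gives the (S)-benzylic centre C4 and water releases the ester by protonolysis.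

Step 2
Reactants: 3 ethyl (S)-3-[4-(benzyloxy)phenyl]butanoate
Product: 4 (S)-3-[4-(benzyloxy)phenyl]butanal
Conditions: i-Bu2AlH (1.05 equiv), CH2Cl2, −78 °C; aqueous potassium sodium tartrate (KNaC4H4O6)
Reagents that add atoms: none
Why: Partial ester reduction by i-Bu2AlH stops at the aluminium hemiacetal at −78 °C and gives the aldehyde on work-up; C4 is beta to the carbonyl and cannot epimerise.

Step 3
Reactants: 4 (S)-3-[4-(benzyloxy)phenyl]butanal
Product: 6 (S)-4-[4-(benzyloxy)phenyl]pentanal, via methyl enol ether 5 (not isolated)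
Conditions: MeOCH2PPh3Cl, KOt-Bu, THF, 0 °C; then 2 M HCl, THF, rt
Reagents that add atoms: (methoxymethyl)triphenylphosphonium chloride, COC[P+](c1ccccc1)(c1ccccc1)c1ccccc1.[Cl-]; water, O
Why: Wittig methoxymethylenation followed by acid hydrolysis of the enol ether is the standard one-carbon aldehyde homologation; the benzyl ether and the remote stereocentre are inert to both stages.

Step 4
Reactants: 6 (S)-4-[4-(benzyloxy)phenyl]pentanal; 7 (E)-but-2-ene
Product: 10 (3R,4S,7S)-7-[4-(benzyloxy)phenyl]-3-methyloct-1-en-4-ol, via crotylborane 8 (not isolated), via borinate ester 9 (not isolated)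
Conditions: 7, KOt-Bu, n-BuLi, THF, −78 to −45 °C; (+)-Ipc2BOMe [from (−)-α-pinene], −78 °C; BF3·OEt2; then 6, −78 °C; NaOH, H2O2, 0 °C to rt
Reagents that add atoms: none
Why: Brown crotylboration through a closed chair transition state; the (E)-crotylborane should give the anti C1'/C1 pair and the isopinocampheyl groups of the (−)-α-pinene series should direct attack to the re face of the aldehyde, giving (3R,4S) under reagent control.

Step 5
Reactants: 10 (3R,4S,7S)-7-[4-(benzyloxy)phenyl]-3-methyloct-1-en-4-ol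
Product: 12 (2R,3S,6S)-6-[4-(benzyloxy)phenyl]-2-methylheptane-1,3-diol, via secondary ozonide 11 (not isolated)
Conditions: O3, CH2Cl2, −78 °C (Sudan Red 7B end point); then NaBH4, MeOH, −78 °C to rt
Reagents that add atoms: ozone, [O-][O+]=O
Why: Ozonolysis of the terminal alkene, which reacts far faster than the benzyloxyarene, with reductive NaBH4 work-up turns the vinyl group into the C2' primary alcohol without touching a stereocentre.

Step 6
Reactants: 12 (2R,3S,6S)-6-[4-(benzyloxy)phenyl]-2-methylheptane-1,3-diol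
Product: 13 (2R,3S,6S)-6-[4-(benzyloxy)phenyl]-1-[(tert-butyldimethylsilyl)oxy]-2-methylheptan-3-ol
Conditions: TBSCl (1.05 equiv), imidazole, CH2Cl2, 0 °C
Reagents that add atoms: tert-butyldimethylsilyl chloride, CC(C)(C)[Si](C)(C)Cl
Why: Silylation with one equivalent of the bulky chlorosilane should select the primary C2' hydroxyl over the secondary C1 hydroxyl.

Step 7
Reactants: 13 (2R,3S,6S)-6-[4-(benzyloxy)phenyl]-1-[(tert-butyldimethylsilyl)oxy]-2-methylheptan-3-ol
Product: 14 (2R,3S,6S)-6-[4-(benzyloxy)phenyl]-1-[(tert-butyldimethylsilyl)oxy]-2-methylheptan-3-yl methanesulfonate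
Conditions: MsCl, Et3N, CH2Cl2, 0 °C
Reagents that add atoms: methanesulfonyl chloride, CS(=O)(=O)Cl
Why: Mesylation through sulfene forms the O–S bond only, so C1 keeps its configuration.

Step 8
Reactants: 14 (2R,3S,6S)-6-[4-(benzyloxy)phenyl]-1-[(tert-butyldimethylsilyl)oxy]-2-methylheptan-3-yl methanesulfonate
Product: 15 (2R,3S,6S)-1-[(tert-butyldimethylsilyl)oxy]-6-(4-hydroxyphenyl)-2-methylheptan-3-yl methanesulfonate
Conditions: H2 (1 atm), Pd/C (10 wt %), EtOAc, rt
Reagents that add atoms: none
Why: Hydrogenolysis of the benzyl aryl ether over Pd/C in a neutral aprotic solvent leaves the alkyl mesylate and the silyl ether untouched.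

Step 9
Reactants: 15 (2R,3S,6S)-1-[(tert-butyldimethylsilyl)oxy]-6-(4-hydroxyphenyl)-2-methylheptan-3-yl methanesulfonate
Product: 17 (1R,4S)-1-[(S)-1-[(tert-butyldimethylsilyl)oxy]propan-2-yl]-4-methylspiro[4.5]deca-6,9-dien-8-one, via potassium phenoxide 16 (not isolated)
Conditions: KOt-Bu (1.05 equiv), t-BuOH (0.01 M), 70 °C
Reagents that add atoms: none
Why: Deprotonation gives phenoxide 16, whose para carbon C5 displaces the C1 mesylate from the rear in an intramolecular SN2 alkylation; the product cannot rearomatise because C5 is quaternary. The closest known reaction type is phenoxide para-alkylation with aryl participation (Ar1-5 closure, the Winstein–Baird spirodienone synthesis), here on a secondary, beta-branched sulfonate. Ring A closes in a 5-exo-tet mode. No stereocentre arises at C5 because the two dienone arms are identical; C1 is inverted from S to R by the SN2 geometry, and C4 and C1' are carried unchanged. The step needs substitution to beat E2 loss of the mesylate and C- to beat O-alkylation: one equivalent of base leaves the weakly basic phenoxide as the only base, high dilution suppresses intermolecular O-alkylation, and the phenoxide oxygen cannot reach C1 within the molecule. The ring carbons ortho to the chain are meta to the oxygen and unactivated, so a six-membered closure should not compete.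

Step 10
Reactants: 17 (1R,4S)-1-[(S)-1-[(tert-butyldimethylsilyl)oxy]propan-2-yl]-4-methylspiro[4.5]deca-6,9-dien-8-one
Product: 19 C2'-O-C6 bridged tricyclic enone (6S), via dienone alcohol 18 (not isolated)
Conditions: n-Bu4NF (1.2 equiv), THF, 0 °C to rt, stirred until the ether ratio no longer changes
Reagents that add atoms: none
Why: Fluoride desilylation releases the C2' alkoxide, which adds 6-exo-trig to the dienone in an intramolecular oxa-Michael desymmetrisation; only C6, on the same side of ring A as the C1 side chain, can be reached with a cis fusion across C1–C5, and since the addition is reversible the cis-fused ether should also be the one that accumulates, which fixes C5 and places the C6 oxygen syn to C1.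

Step 11
Reactants: 19 C2'-O-C6 bridged tricyclic enone (6S)
Product: 20 C2'-O-C6 bridged tricyclic ketone (6S)
Conditions: H2 (1 atm), Pd/C (10 wt %), EtOAc, rt
Reagents that add atoms: none
Why: Heterogeneous hydrogenation saturates the only remaining C=C (C9=C10) of the enone, leaving the ketone and the ether intact and creating no stereocentre.

Step 12
Reactants: 20 C2'-O-C6 bridged tricyclic ketone (6S)
Product: 21 (1R,4S,5S)-1-[(S)-1-[(tert-butyldimethylsilyl)oxy]propan-2-yl]-4-methylspiro[4.5]dec-6-en-8-one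
Conditions: TBSCl (3 equiv), DBU (4 equiv), toluene, 80 °C; aqueous citric acid work-up
Reagents that add atoms: tert-butyldimethylsilyl chloride, CC(C)(C)[Si](C)(C)Cl
Why: Retro-oxa-Michael (E1cB) opening, in which DBU enolises toward C7 and the C6–O bond is expelled, is drained by irreversible silylation of the liberated primary alcohol; C5 is now stereogenic on its own because one arm is saturated.

Step 13
Reactants: 21 (1R,4S,5S)-1-[(S)-1-[(tert-butyldimethylsilyl)oxy]propan-2-yl]-4-methylspiro[4.5]dec-6-en-8-one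
Product: 23 (1R,4S,5R)-1-[(S)-1-[(tert-butyldimethylsilyl)oxy]propan-2-yl]-4-methylspiro[4.5]dec-7-en-8-yl trifluoromethanesulfonate, via lithium enolate 22 (not isolated)
Conditions: Li[BH(s-Bu)3] (1.1 equiv), THF, −78 °C; then N-(5-chloropyridin-2-yl)bis(trifluoromethanesulfonyl)imide, −78 °C to rt
Reagents that add atoms: N-(5-chloropyridin-2-yl)bis(trifluoromethanesulfonyl)imide, O=S(=O)(N(c1ccc(Cl)cn1)S(=O)(=O)C(F)(F)F)C(F)(F)F
Why: Reductive enol triflation: conjugate hydride addition of the bulky trialkylborohydride to the beta-unsubstituted cyclohexenone gives the C7=C8 enolate regiospecifically, and the triflimide traps it on oxygen.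

Step 14
Reactants: 23 (1R,4S,5R)-1-[(S)-1-[(tert-butyldimethylsilyl)oxy]propan-2-yl]-4-methylspiro[4.5]dec-7-en-8-yl trifluoromethanesulfonate
Product: 24 tert-butyl{(S)-2-[(1R,4S,5R)-4,8-dimethylspiro[4.5]dec-7-en-1-yl]propoxy}dimethylsilane
Conditions: MeMgBr (2 equiv), Fe(acac)3 (10 mol %), THF/NMP, −30 to 0 °C
Reagents that add atoms: methylmagnesium bromide, C[Mg]Br
Why: Iron-catalysed Kumada-type cross-coupling of an alkenyl triflate with a methyl Grignard reagent (Fürstner conditions) replaces the triflate by methyl without moving the double bond.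

Step 15
Reactants: 24 tert-butyl{(S)-2-[(1R,4S,5R)-4,8-dimethylspiro[4.5]dec-7-en-1-yl]propoxy}dimethylsilane
Product: 25 (S)-2-[(1R,4S,5R)-4,8-dimethylspiro[4.5]dec-7-en-1-yl]propan-1-ol
Conditions: n-Bu4NF, THF, rt
Reagents that add atoms: none
Why: Fluoride desilylation of a primary silyl ether; with the enone gone the free alcohol can no longer re-add to ring B.

Step 16
Reactants: 25 (S)-2-[(1R,4S,5R)-4,8-dimethylspiro[4.5]dec-7-en-1-yl]propan-1-ol
Product: 26 (1R,4S,5R)-1-[(S)-1-iodopropan-2-yl]-4,8-dimethylspiro[4.5]dec-7-ene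
Conditions: I2, PPh3, imidazole, CH2Cl2, 0 °C to rt
Reagents that add atoms: iodine, II
Why: Appel-type (Garegg–Samuelsson) iodination converts the primary alcohol into the iodide at the non-stereogenic C2'.

Step 17
Reactants: 27 (R)-3-bromo-2-methylpropan-1-ol
Product: 28 (R)-(3-bromo-2-methylpropoxy)(tert-butyl)dimethylsilane
Conditions: TBSCl, imidazole, CH2Cl2, rt
Reagents that add atoms: tert-butyldimethylsilyl chloride, CC(C)(C)[Si](C)(C)Cl
Why: Standard silylation of a primary alcohol; the bromide is inert.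

Step 18
Reactants: 28 (R)-(3-bromo-2-methylpropoxy)(tert-butyl)dimethylsilane
Product: 30 (S)-4-[(tert-butyldimethylsilyl)oxy]-3-methylbutan-1-ol, via Grignard reagent 29 (not isolated)
Conditions: Mg, THF, reflux; then paraformaldehyde, THF, 0 °C to reflux
Reagents that add atoms: paraformaldehyde (formaldehyde unit), C=O
Why: Grignard formation and addition to formaldehyde is a one-carbon homologation that supplies C3'; the stereocentre (C5') is beta to magnesium and not involved.

Step 19
Reactants: 30 (S)-4-[(tert-butyldimethylsilyl)oxy]-3-methylbutan-1-ol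
Product: 31 (S)-(4-bromo-2-methylbutoxy)(tert-butyl)dimethylsilane
Conditions: CBr4, PPh3, CH2Cl2, 0 °C
Reagents that add atoms: carbon tetrabromide, BrC(Br)(Br)Br
Why: Appel bromination of a primary alcohol under neutral conditions that the silyl ether tolerates.

Step 20
Reactants: 26 (1R,4S,5R)-1-[(S)-1-iodopropan-2-yl]-4,8-dimethylspiro[4.5]dec-7-ene; 31 (S)-(4-bromo-2-methylbutoxy)(tert-butyl)dimethylsilane
Product: 33 tert-butyl{[(2S,6R)-6-[(1R,4S,5R)-4,8-dimethylspiro[4.5]dec-7-en-1-yl]-2-methylheptyl]oxy}dimethylsilane, via Grignard reagent 32 (not isolated)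
Conditions: 31 (3 equiv), Mg, THF, 40 °C; then 26, Li2CuCl4 (5 mol %), THF/NMP, −20 °C to rt
Reagents that add atoms: none
Why: Copper-catalysed (Kochi-type) alkyl–alkyl coupling of a primary iodide with a primary Grignard reagent forms C2'–C3' without touching a stereocentre or the trisubstituted alkene.

Step 21
Reactants: 33 tert-butyl{[(2S,6R)-6-[(1R,4S,5R)-4,8-dimethylspiro[4.5]dec-7-en-1-yl]-2-methylheptyl]oxy}dimethylsilane
Product: 35 (2S,6R)-6-[(1R,4S,5R)-4,8-dimethylspiro[4.5]dec-7-en-1-yl]-2-methylheptyl acetate, via primary alcohol 34 (not isolated)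
Conditions: n-Bu4NF, THF, rt; then Ac2O, Et3N, DMAP (cat.), rt
Reagents that add atoms: acetic anhydride, CC(=O)OC(C)=O
Why: Fluoride desilylation followed by DMAP-catalysed acylation in the same flask installs the C6' acetate before any other hydroxyl exists in the molecule.

Step 22
Reactants: 35 (2S,6R)-6-[(1R,4S,5R)-4,8-dimethylspiro[4.5]dec-7-en-1-yl]-2-methylheptyl acetate
Product: 36 (2S,6R)-6-[(1R,4S,5S)-9-hydroxy-4,8-dimethylspiro[4.5]dec-7-en-1-yl]-2-methylheptyl acetate (mixture of C9 epimers)
Conditions: SeO2 (0.5 equiv), t-BuOOH, CH2Cl2, rt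
Reagents that add atoms: selenium dioxide, O=[Se]=O; tert-butyl hydroperoxide, CC(C)(C)OO
Why: SeO2 allylic oxidation (ene reaction, then [2,3]-sigmatropic shift) should place oxygen on the ring CH2 attached to the more substituted alkene carbon, C9, with the double bond returned to C7=C8 (Guillemonat rule); the C9 epimer ratio is of no consequence.

Step 23
Reactants: 36 (2S,6R)-6-[(1R,4S,5S)-9-hydroxy-4,8-dimethylspiro[4.5]dec-7-en-1-yl]-2-methylheptyl acetate (mixture of C9 epimers, with any enone already formed)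
Product: 37 (2S,6R)-6-[(1R,4S,5S)-4,8-dimethyl-9-oxospiro[4.5]dec-7-en-1-yl]-2-methylheptyl acetate
Conditions: Dess–Martin periodinane, CH2Cl2, rt
Reagents that add atoms: none
Why: Dess–Martin oxidation converges both allylic alcohol epimers to a single enone without touching the acetate.

Step 24
Reactants: 37 (2S,6R)-6-[(1R,4S,5S)-4,8-dimethyl-9-oxospiro[4.5]dec-7-en-1-yl]-2-methylheptyl acetate
Product: 38 (2S,6R)-6-[(1R,4S,5S,9S)-9-hydroxy-4,8-dimethylspiro[4.5]dec-7-en-1-yl]-2-methylheptyl acetate
Conditions: (R)-1-methyl-3,3-diphenyltetrahydro-1H,3H-pyrrolo[1,2-c][1,3,2]oxazaborole [(R)-Me-CBS, 0.5 equiv], catecholborane, toluene, −78 °C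
Reagents that add atoms: none
Why: Corey–Bakshi–Shibata reduction, in which the (R)-oxazaborolidine binds the ketone with the alkenyl (C8) side as the large group and should deliver hydride to the face giving (9S), overriding the weak bias of the remote spiro centre; the acetate is inert to catecholborane at −78 °C.

**Compound list**
1 | 4-(benzyloxy)phenylboronic acid | OB(O)c1ccc(OCc2ccccc2)cc1 | starting material
2 | ethyl (E)-but-2-enoate | CCOC(=O)/C=C/C | starting material
3 | ethyl (S)-3-[4-(benzyloxy)phenyl]butanoate | CCOC(=O)C[C@H](C)c1ccc(OCc2ccccc2)cc1 | intermediate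
4 | (S)-3-[4-(benzyloxy)phenyl]butanal | O=CC[C@H](C)c1ccc(OCc2ccccc2)cc1 | intermediate
5 | 1-(benzyloxy)-4-[(2S)-5-methoxypent-4-en-2-yl]benzene (E/Z mixture) | COC=CC[C@H](C)c1ccc(OCc2ccccc2)cc1 | intermediate
6 | (S)-4-[4-(benzyloxy)phenyl]pentanal | O=CCC[C@H](C)c1ccc(OCc2ccccc2)cc1 | intermediate
7 | (E)-but-2-ene | C/C=C/C | starting material
8 | (E)-but-2-enylbis(isopinocampheyl)borane, (−)-α-pinene series | C/C=C/CB([C@H]1C[C@H]2C[C@@H]([C@@H]1C)C2(C)C)[C@H]1C[C@H]2C[C@@H]([C@@H]1C)C2(C)C | intermediate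
9 | bis(isopinocampheyl)borinate ester of 10 | C=C[C@@H](C)[C@@H](OB([C@H]1C[C@H]2C[C@@H]([C@@H]1C)C2(C)C)[C@H]1C[C@H]2C[C@@H]([C@@H]1C)C2(C)C)CC[C@H](C)c1ccc(OCc2ccccc2)cc1 | intermediate
10 | (3R,4S,7S)-7-[4-(benzyloxy)phenyl]-3-methyloct-1-en-4-ol | C=C[C@@H](C)[C@@H](O)CC[C@H](C)c1ccc(OCc2ccccc2)cc1 | intermediate
11 | secondary ozonide (3-substituted 1,2,4-trioxolane) of 10, epimers at the trioxolane carbon | C1OC(OO1)[C@@H](C)[C@@H](O)CC[C@H](C)c1ccc(OCc2ccccc2)cc1 | intermediate
12 | (2R,3S,6S)-6-[4-(benzyloxy)phenyl]-2-methylheptane-1,3-diol | OC[C@@H](C)[C@@H](O)CC[C@H](C)c1ccc(OCc2ccccc2)cc1 | intermediate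
13 | (2R,3S,6S)-6-[4-(benzyloxy)phenyl]-1-[(tert-butyldimethylsilyl)oxy]-2-methylheptan-3-ol | CC(C)(C)[Si](C)(C)OC[C@@H](C)[C@@H](O)CC[C@H](C)c1ccc(OCc2ccccc2)cc1 | intermediate
14 | (2R,3S,6S)-6-[4-(benzyloxy)phenyl]-1-[(tert-butyldimethylsilyl)oxy]-2-methylheptan-3-yl methanesulfonate | CC(C)(C)[Si](C)(C)OC[C@@H](C)[C@@H](OS(C)(=O)=O)CC[C@H](C)c1ccc(OCc2ccccc2)cc1 | intermediate
15 | (2R,3S,6S)-1-[(tert-butyldimethylsilyl)oxy]-6-(4-hydroxyphenyl)-2-methylheptan-3-yl methanesulfonate (key-step precursor) | CC(C)(C)[Si](C)(C)OC[C@@H](C)[C@@H](OS(C)(=O)=O)CC[C@H](C)c1ccc(O)cc1 | intermediate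
16 | potassium phenoxide of 15 | CC(C)(C)[Si](C)(C)OC[C@@H](C)[C@@H](OS(C)(=O)=O)CC[C@H](C)c1ccc([O-])cc1.[K+] | intermediate
17 | (1R,4S)-1-[(S)-1-[(tert-butyldimethylsilyl)oxy]propan-2-yl]-4-methylspiro[4.5]deca-6,9-dien-8-one (key-step product) | CC(C)(C)[Si](C)(C)OC[C@@H](C)[C@H]1CC[C@H](C)C12C=CC(=O)C=C2 | intermediate
18 | (1R,4S)-1-[(S)-1-hydroxypropan-2-yl]-4-methylspiro[4.5]deca-6,9-dien-8-one | OC[C@@H](C)[C@H]1CC[C@H](C)C12C=CC(=O)C=C2 | intermediate
19 | tricyclic ether enone: C2' oxygen bonded to C6 (6S, oxygen on the face of ring B that carries C1); tetrahydropyran cis-fused to ring A across C1–C5 and to ring B across C5–C6; C8 ketone, C9=C10 | O1C[C@@H](C)[C@H]2CC[C@H](C)[C@@]23[C@@H]1CC(=O)C=C3 | intermediate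
20 | 9,10-dihydro derivative of 19 (saturated tricyclic ether ketone) | O1C[C@@H](C)[C@H]2CC[C@H](C)[C@@]23[C@@H]1CC(=O)CC3 | intermediate
21 | (1R,4S,5S)-1-[(S)-1-[(tert-butyldimethylsilyl)oxy]propan-2-yl]-4-methylspiro[4.5]dec-6-en-8-one | CC(C)(C)[Si](C)(C)OC[C@@H](C)[C@H]1CC[C@H](C)[C@@]12C=CC(=O)CC2 | intermediate
22 | lithium C7=C8 enolate from 21 | CC(C)(C)[Si](C)(C)OC[C@@H](C)[C@H]1CC[C@H](C)[C@@]12CC=C([O-])CC2.[Li+] | intermediate
23 | (1R,4S,5R)-1-[(S)-1-[(tert-butyldimethylsilyl)oxy]propan-2-yl]-4-methylspiro[4.5]dec-7-en-8-yl trifluoromethanesulfonate | CC(C)(C)[Si](C)(C)OC[C@@H](C)[C@H]1CC[C@H](C)[C@@]12CC=C(OS(=O)(=O)C(F)(F)F)CC2 | intermediate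
24 | tert-butyl{(S)-2-[(1R,4S,5R)-4,8-dimethylspiro[4.5]dec-7-en-1-yl]propoxy}dimethylsilane | CC(C)(C)[Si](C)(C)OC[C@@H](C)[C@H]1CC[C@H](C)[C@@]12CC=C(C)CC2 | intermediate
25 | (S)-2-[(1R,4S,5R)-4,8-dimethylspiro[4.5]dec-7-en-1-yl]propan-1-ol | OC[C@@H](C)[C@H]1CC[C@H](C)[C@@]12CC=C(C)CC2 | intermediate
26 | (1R,4S,5R)-1-[(S)-1-iodopropan-2-yl]-4,8-dimethylspiro[4.5]dec-7-ene | IC[C@@H](C)[C@H]1CC[C@H](C)[C@@]12CC=C(C)CC2 | intermediate
27 | (R)-3-bromo-2-methylpropan-1-ol | OC[C@@H](C)CBr | starting material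
28 | (R)-(3-bromo-2-methylpropoxy)(tert-butyl)dimethylsilane | CC(C)(C)[Si](C)(C)OC[C@@H](C)CBr | intermediate
29 | (R)-{3-[(tert-butyldimethylsilyl)oxy]-2-methylpropyl}magnesium bromide | CC(C)(C)[Si](C)(C)OC[C@@H](C)C[Mg]Br | intermediate
30 | (S)-4-[(tert-butyldimethylsilyl)oxy]-3-methylbutan-1-ol | CC(C)(C)[Si](C)(C)OC[C@@H](C)CCO | intermediate
31 | (S)-(4-bromo-2-methylbutoxy)(tert-butyl)dimethylsilane | CC(C)(C)[Si](C)(C)OC[C@@H](C)CCBr | intermediate
32 | (S)-{4-[(tert-butyldimethylsilyl)oxy]-3-methylbutyl}magnesium bromide | CC(C)(C)[Si](C)(C)OC[C@@H](C)CC[Mg]Br | intermediate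
33 | tert-butyl{[(2S,6R)-6-[(1R,4S,5R)-4,8-dimethylspiro[4.5]dec-7-en-1-yl]-2-methylheptyl]oxy}dimethylsilane | CC(C)(C)[Si](C)(C)OC[C@@H](C)CCC[C@@H](C)[C@H]1CC[C@H](C)[C@@]12CC=C(C)CC2 | intermediate
34 | (2S,6R)-6-[(1R,4S,5R)-4,8-dimethylspiro[4.5]dec-7-en-1-yl]-2-methylheptan-1-ol | OC[C@@H](C)CCC[C@@H](C)[C@H]1CC[C@H](C)[C@@]12CC=C(C)CC2 | intermediate
35 | (2S,6R)-6-[(1R,4S,5R)-4,8-dimethylspiro[4.5]dec-7-en-1-yl]-2-methylheptyl acetate | CC(=O)OC[C@@H](C)CCC[C@@H](C)[C@H]1CC[C@H](C)[C@@]12CC=C(C)CC2 | intermediate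
36 | (2S,6R)-6-[(1R,4S,5S)-9-hydroxy-4,8-dimethylspiro[4.5]dec-7-en-1-yl]-2-methylheptyl acetate, mixture of C9 epimers | CC(=O)OC[C@@H](C)CCC[C@@H](C)[C@H]1CC[C@H](C)[C@@]12CC=C(C)C(O)C2 | intermediate
37 | (2S,6R)-6-[(1R,4S,5S)-4,8-dimethyl-9-oxospiro[4.5]dec-7-en-1-yl]-2-methylheptyl acetate | CC(=O)OC[C@@H](C)CCC[C@@H](C)[C@H]1CC[C@H](C)[C@@]12CC=C(C)C(=O)C2 | intermediate
38 | (2S,6R)-6-[(1R,4S,5S,9S)-9-hydroxy-4,8-dimethylspiro[4.5]dec-7-en-1-yl]-2-methylheptyl acetate (CNP0304655.1) | CC(=O)OC[C@@H](C)CCC[C@@H](C)[C@H]1CC[C@H](C)[C@@]12CC=C(C)[C@@H](O)C2 | target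

**Step count**
Total: 24 steps. Longest linear sequence: 21 steps (steps 1–16 and 20–24); the C3'–C6' bromide 31 takes 3 steps (17–19).

**Steps most likely to fail**

Step 9. What may go wrong: E2 elimination of the hindered secondary mesylate, or its ionisation with hydride shift, may outrun the congested C5–C1 bond formation. Fallback: the electrophile is changed from an open-chain mesylate to a 1,3-cyclic sulfate, which reacts at lower temperature and carries the C2' oxygen as its own leaving group. It sets out from diol 12. 1,1'-Sulfonyldiimidazole and NaH in THF should give (4S,5R)-4-[(3S)-3-[4-(benzyloxy)phenyl]butyl]-5-methyl-1,3,2-dioxathiane 2,2-dioxide F1. Hydrogenolysis over Pd/C in EtOAc should give the phenol (4S,5R)-4-[(3S)-3-(4-hydroxyphenyl)butyl]-5-methyl-1,3,2-dioxathiane 2,2-dioxide F2. KOt-Bu in dilute t-BuOH at room temperature should open the sulfate at C1 with inversion, the only intramolecular mode that gives a five-membered ring, to potassium (S)-2-[(1R,4S)-4-methyl-8-oxospiro[4.5]deca-6,9-dien-1-yl]propyl sulfate F3. Hydrolysis of the sulfate monoester with catalytic H2SO4 and water in THF gives alcohol 18, which on addition of a trace of K2CO3 closes to 19, where the route is rejoined.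

Step 10. What may go wrong: poor discrimination between the two diastereotopic enone arms, that is closure onto C10 or an equilibrium mixture of both ethers. Fallback: the tether is given up and the arms are distinguished by a catalyst. It sets out from 17. Ene-reductases of the old yellow enzyme family (for example YqjM or OPR3, with NADP+, glucose and glucose dehydrogenase in pH 7 buffer at 30 °C) are known to reduce one C=C of 4,4-disubstituted cyclohexa-2,5-dienones. A panel of stereocomplementary enzymes would be screened for the one that reduces C9=C10 of 17. This gives 21 directly, so steps 10–12 are bypassed and the route is rejoined at 21. No new compound is formed.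

Step 12. What may go wrong: the ring-opening equilibrium may not be drained, either because E1cB elimination under an amine base is too slow or because silylation of the ketone enol competes with opening. Fallback: the ketone is activated covalently, so that ring opening is driven by conjugation and not by trapping. It sets out from 20. Condensation with pyrrolidine (catalytic TsOH, benzene, reflux with water removal) gives the enamine toward C7. This should expel the C6 alkoxide through the conjugated iminium ion and then lose a C9 proton, giving the cross-conjugated aminodiene (S)-2-[(1R,4S,5S)-4-methyl-8-(pyrrolidin-1-yl)spiro[4.5]deca-6,8-dien-1-yl]propan-1-ol F4, to which the alcohol cannot add back. Silylation (TBSCl, imidazole, CH2Cl2) gives 1-[(1R,4S,5S)-1-[(S)-1-[(tert-butyldimethylsilyl)oxy]propan-2-yl]-4-methylspiro[4.5]deca-6,8-dien-8-yl]pyrrolidine F5. Hydrolysis in buffered aqueous acetic acid (AcOH, NaOAc, THF/H2O) returns enone 21, where the route is rejoined.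

**Further compounds**
F1 | step 9 | (4S,5R)-4-[(3S)-3-[4-(benzyloxy)phenyl]butyl]-5-methyl-1,3,2-dioxathiane 2,2-dioxide | O=S1(=O)OC[C@@H](C)[C@H](CC[C@H](C)c2ccc(OCc3ccccc3)cc2)O1
F2 | step 9 | (4S,5R)-4-[(3S)-3-(4-hydroxyphenyl)butyl]-5-methyl-1,3,2-dioxathiane 2,2-dioxide | O=S1(=O)OC[C@@H](C)[C@H](CC[C@H](C)c2ccc(O)cc2)O1
F3 | step 9 | potassium (S)-2-[(1R,4S)-4-methyl-8-oxospiro[4.5]deca-6,9-dien-1-yl]propyl sulfate | [K+].[O-]S(=O)(=O)OC[C@@H](C)[C@H]1CC[C@H](C)C12C=CC(=O)C=C2
F0 | step 10 | none | none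
F4 | step 12 | (S)-2-[(1R,4S,5S)-4-methyl-8-(pyrrolidin-1-yl)spiro[4.5]deca-6,8-dien-1-yl]propan-1-ol | OC[C@@H](C)[C@H]1CC[C@H](C)[C@@]12C=CC(N3CCCC3)=CC2
F5 | step 12 | 1-[(1R,4S,5S)-1-[(S)-1-[(tert-butyldimethylsilyl)oxy]propan-2-yl]-4-methylspiro[4.5]deca-6,8-dien-8-yl]pyrrolidine | CC(C)(C)[Si](C)(C)OC[C@@H](C)[C@H]1CC[C@H](C)[C@@]12C=CC(N3CCCC3)=CC2
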